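## Analysis of the target

The target is a cyclohexane fused to an oxirane (a 7-oxabicyclo[4.1.0]heptane) in which every ring carbon is a stereocentre. Numbering used throughout: C1 is the quaternary oxirane carbon and carries the benzoyloxymethyl carbon C7; C2 and C3 carry the acetoxy groups, C4 and C5 the free hydroxyls, and C6 is the oxirane CH. With the ring drawn flat, the oxirane oxygen, O2 and O4 lie on one face (the lower face) and C7, O3 and O5 on the other (the upper face). O2 to O5 are therefore all-trans, the oxirane is cis to O2 and trans to O5, and the absolute configuration is 1S,2R,3S,4R,5R,6S. The sensitive groups are the oxirane (acid, nucleophiles) and three esters of two kinds placed next to free hydroxyls, so that any alkoxide late in the route invites acyl migration. The difficulty is twofold: a fully substituted carbinol carbon has to be set in absolute terms inside six contiguous oxygenated stereocentres, and five oxygens must end in three different states (benzoate, acetate, free hydroxyl) beside the oxirane. The plan rests on C1 being a tertiary carbinol carbon flanked by two one-carbon arms, C7 and C6. That is C4 of a 4-C-hydroxymethyl pentofuranose, with C2 and C3 mapping onto C3 and C2 of D-glucose. An alkene at C5=C6 beside this carbinol can then deliver O5 and the C1–C6 oxirane together, by upper-face epoxidation and migration of the oxirane towards C1.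

## Retrosynthetic reasoning

**Esters and silyl groups (26 back to 22).** The two O–Si bonds of 25, the acetyl C–O bonds of 25 and the benzoyl C–O bond of 24 are cut first. The esters are placed last because none of them survives the organomagnesium reagent or the alkoxide of the oxirane migration. C7–O, O2 and O3 therefore travel as naphthalen-2-ylmethyl (NAP) ethers, which come off together under neutral oxidative conditions, and O4/O5 travel as triethylsilyl ethers in 22. In 23 the primary C7 hydroxyl is told apart from the two hindered secondary ones by rate.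

**Oxirane migration (21 back to 19).** The C6–O1 bond is cut and the oxygen on C5 is reconnected to C6, which gives the upper-face C5–C6 oxirane 19 with O1 on the lower face. The forward reaction must free O1 and let it attack C6 from the face opposite the oxirane. It sets C6, reveals O5 on the upper face and ends in the more substituted oxirane.

**Oxirane from alkene (19 back to 17).** Both C–O bonds of the C5–C6 oxirane are cut. The forward epoxidation must occur on the upper face only. In 18 both allylic oxygens (O1, O4) sit on the lower face as silyl ethers, and capping O1 also removes the hydrogen bond that would otherwise steer a peracid to the lower face.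

**Ring closure (17 back to 16).** The C5=C6 bond is cut. It is the one ring bond whose formation creates no stereocentre; it lies beside the finished quaternary carbinol and away from the C2–C4 array. It leaves exactly the alkene that the two disconnections above need. All stereochemistry of C1–C4 is thereby moved into acyclic sugar chemistry, and the forward step only has to join two vinyl groups.

**C4–C5 bond (16 back to 13 and 14).** The secondary carbinol C4 is cut from its vinyl group, which leads to lactol 13 and vinylmagnesium bromide 14. The furanose ring oxygen becomes the tertiary hydroxyl O1 of 15. The forward addition must place O4 threo to O3, which chelation through the neighbouring ether oxygen should provide.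

**Protecting-group exchange (13 back to 10).** O3 (ring numbering) must be capped before O4 exists; otherwise two vicinal secondary hydroxyls would have to be distinguished. The acetals of 10 are therefore exchanged for three NAP ethers through the methyl furanoside 11 and its ether 12. NAP is chosen because it survives the aqueous acid that unmasks 13, which a 4-methoxybenzyl ether would not.

**C6 arm (10 back to 8).** The terminal methylene of the vinyl group is cut (methylenation of aldehyde 9), and 9 goes back to the free hydroxymethyl arm of 8.

**Telling the two arms apart (8 back to 7).** The acetal C–O bond to the hydroxymethyl oxygen is cut. In the forward direction the 4-methoxybenzyl ether on O3 of the sugar is oxidised and captured by the arm on its own face only. This differentiation creates the quaternary stereocentre.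

**Quaternary carbon (7 back to 1 and 4).** The C4–CH2OH bond of the sugar is cut (aldol with formaldehyde 4, then hydride transfer), which leads through diol 3 and ether 2 to diacetone glucose 1.

## Alternatives that were turned down

Alternative 1: The ring is taken from an arene. The C2–O bond is cut by a retro-oxa-Michael step, which leads to the achiral para-quinol A1, accessible by oxidative dearomatisation of a 4-substituted phenol.
- Forward key step: an arylboronic acid esterifies the tertiary hydroxyl and, under a chiral bifunctional amine–thiourea, its remaining B–OH adds to one of the two enantiotopic β-carbons. This gives the cis-fused phenylboronate A2.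
- For: two steps buy the carbocycle, the quaternary C1 with its benzoate arm, and O2 cis to O1 as required. In step count to a ring with C1 and C2 defined, this is clearly stronger than the chosen route.
- Against: the absolute configuration depends on catalyst enantioselectivity with an untested substrate. A2 is a β-alkoxy ketone that can revert by retro-Michael reaction or aromatise. Four centres remain: O3 next to the ketone and trans to O2, a lower-face reduction at C4, then the same alkene-to-oxirane-to-migration endgame. Each relies on substrate control in a flexible enone, and the benzoate sits next to the tertiary alkoxide during the migration.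
- Comparison: the chosen strategy offers C1–C3 fixed by D-glucose and esters introduced only after all base chemistry.

Alternative 2: Both C–O bonds at C1 and C4 are cut at once, back to dioxygen and the cyclohexa-1,3-diene A3.
- Forward key step: sensitised photooxygenation, in which singlet oxygen adds across C1 and C4 on the face of the free C2 hydroxyl, giving the bicyclic endoperoxide A4.
- For: one step places O1 and O4 on the lower face and leaves the C5=C6 alkene. Reduction of the O–O bond would give the unprotected counterpart of 17, and isomerisation to the syn-bis-oxirane followed by opening at C5 would reach the target pattern almost directly. This is the shortest endgame of all and stronger than the chosen route on step economy.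
- Against: A3 must first be made enantiopure. It is a dihydroarene with allylic oxygen leaving groups, which aromatises by loss of water or acetic acid, and its vicinal hydroxy acetate can migrate. Facial selectivity rests on hydrogen-bond steering of a small electrophile, and the site of opening of a bis-oxirane (C5 against C4) is not controlled by anything in the structure.
- Comparison: the chosen strategy fixes every stereocentre of C1–C4 before the ring exists and closes the ring by a reaction that cannot affect them.

Alternative 3: The C1–C6 oxirane is traced back through two successive oxirane migrations to the lower-face 4,5-oxirane A6, which derives from the microbial ipso,ortho-cis-dihydrodiol of benzoic acid, A5.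
- Forward key step: base lets O6 open the 4,5-oxirane at C5, and then lets O1 open the new upper-face 5,6-oxirane at C6, giving A7.
- For: A5 already holds the whole carbon skeleton with C1 and C2 in the right absolute sense, so no C–C bond has to be made. The cascade ends in the same thermodynamic sink as step 15. On skeleton economy and probably on step count it is stronger.
- Against: A5 is a fermentation product of a mutant strain and not a catalogue chemical. Turning its diene into A6 needs three more oxygens with site and face control (O3 and O6 upper, oxirane lower). Two equilibria in series are run with the benzoate beside the tertiary alkoxide, where acyl migration or saponification can occur.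
- Comparison: the chosen strategy starts from a commodity sugar, needs one migration only, and carries no ester through base.

Key step: step 12

Remark on the chemistry: PMB = 4-methoxybenzyl, NAP = naphthalen-2-ylmethyl; the acetal carbon of 8–10 and the anomeric carbon of 11–13 are carried as epimer mixtures and left open in the SMILES, because both centres are destroyed in steps 7 and 10; ring numbering C1–C7 is also used for the acyclic compounds 15 and 16.

## Route

Step 1
Reactants: 1 1,2:5,6-di-O-isopropylidene-α-D-glucofuranose
Product: 2 1,2:5,6-di-O-isopropylidene-3-O-(4-methoxybenzyl)-α-D-glucofuranose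
Conditions: NaH, PMBCl, n-Bu4NI (cat.), DMF, 0 °C → rt
Reagents that add atoms: 4-methoxybenzyl chloride, COc1ccc(CCl)cc1
Why: Williamson etherification of the only free hydroxyl; the ether blocks O3 against β-elimination in step 3 and is the handle for step 4.

Step 2
Reactants: 2 1,2:5,6-di-O-isopropylidene-3-O-(4-methoxybenzyl)-α-D-glucofuranose
Product: 3 1,2-O-isopropylidene-3-O-(4-methoxybenzyl)-α-D-glucofuranose
Conditions: AcOH/H2O (3:2), rt
Reagents that add atoms: none
Why: Selective acetal hydrolysis; the side-chain dioxolane cleaves far faster than the ring-fused anomeric 1,2-acetal, and the PMB ether is stable to aqueous acetic acid at room temperature.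

Step 3
Reactants: 3 1,2-O-isopropylidene-3-O-(4-methoxybenzyl)-α-D-glucofuranose; 4 formaldehyde
Product: 7 4-C-(hydroxymethyl)-1,2-O-isopropylidene-3-O-(4-methoxybenzyl)-β-L-threo-pentofuranose, via pentodialdofuranose aldehyde 5 (not isolated), via hydroxymethyl aldol adduct 6 (not isolated)
Conditions: NaIO4, THF/H2O, 0 °C → rt; filter; then 37% aq. CH2O, 2 M NaOH, THF/H2O, rt
Reagents that add atoms: formaldehyde, C=O
Why: Glycol cleavage gives aldehyde 5, whose single α-hydrogen is replaced by CH2OH in a crossed aldol addition; the non-enolisable adduct 6 is then reduced by crossed Cannizzaro hydride transfer from formaldehyde hydrate. Both C4 epimers of 6 give the same diol 7, so no selectivity is needed here.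

Step 4
Reactants: 7 4-C-(hydroxymethyl)-1,2-O-isopropylidene-3-O-(4-methoxybenzyl)-β-L-threo-pentofuranose
Product: 8 4-C-(hydroxymethyl)-1,2-O-isopropylidene-3,5-O-(4-methoxybenzylidene)-α-D-xylofuranose
Conditions: DDQ (1.2 equiv), 4 Å molecular sieves, CH2Cl2, 0 °C → rt
Reagents that add atoms: none
Why: Anhydrous DDQ oxidation of the PMB ether gives an oxocarbenium ion on O3, which is captured by the hydroxymethyl group on the same (upper) face to give the cis-fused 1,3-dioxane; closure by the other arm would need a strained trans-fused ring. This differentiation of the two arms sets the quaternary stereocentre (later C1): the arm cis to O3 becomes C7 and the free arm becomes C6.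

Step 5
Reactants: 8 4-C-(hydroxymethyl)-1,2-O-isopropylidene-3,5-O-(4-methoxybenzylidene)-α-D-xylofuranose
Product: 9 4-C-formyl-1,2-O-isopropylidene-3,5-O-(4-methoxybenzylidene)-α-D-xylofuranose
Conditions: Dess–Martin periodinane, pyridine, CH2Cl2, 0 °C → rt
Reagents that add atoms: none
Why: Dess–Martin oxidation of the remaining neopentylic primary alcohol under buffered conditions that spare both acetals; the aldehyde has no α-hydrogen and can neither epimerise nor eliminate.

Step 6
Reactants: 9 4-C-formyl-1,2-O-isopropylidene-3,5-O-(4-methoxybenzylidene)-α-D-xylofuranose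
Product: 10 4-C-ethenyl-1,2-O-isopropylidene-3,5-O-(4-methoxybenzylidene)-α-D-xylofuranose
Conditions: Ph3PCH3Br, KN(SiMe3)2, THF, −78 °C → rt
Reagents that add atoms: methyltriphenylphosphonium bromide, C[P+](c1ccccc1)(c1ccccc1)c1ccccc1.[Br-]
Why: Wittig methylenation; the unstabilised ylide is reactive enough for an α-quaternary aldehyde, which cannot enolise.

Step 7
Reactants: 10 4-C-ethenyl-1,2-O-isopropylidene-3,5-O-(4-methoxybenzylidene)-α-D-xylofuranose
Product: 11 methyl 4-C-ethenyl-D-xylofuranoside (anomer mixture)
Conditions: 0.1 M HCl in MeOH (from AcCl), 0 °C → rt; quench Et3N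
Reagents that add atoms: methanol, CO
Why: Acid methanolysis removes the electron-rich benzylidene acetal first; the 1,2-acetal then opens through the furanosyl oxocarbenium ion, which methanol traps as the methyl furanosides (kinetic Fischer-type glycosidation). The reaction is stopped before ring expansion to pyranosides through O5 can set in.

Step 8
Reactants: 11 methyl 4-C-ethenyl-D-xylofuranoside
Product: 12 methyl 4-C-ethenyl-2,3,5-tri-O-(naphthalen-2-ylmethyl)-D-xylofuranoside (anomer mixture)
Conditions: NaH, 2-(bromomethyl)naphthalene, n-Bu4NI (cat.), DMF, 0 °C → rt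
Reagents that add atoms: 2-(bromomethyl)naphthalene, BrCc1ccc2ccccc2c1
Why: Threefold Williamson etherification; NAP ethers tolerate the acid of step 9 like benzyl ethers but are removable with DDQ beside an oxirane at the end.

Step 9
Reactants: 12 methyl 4-C-ethenyl-2,3,5-tri-O-(naphthalen-2-ylmethyl)-D-xylofuranoside
Product: 13 4-C-ethenyl-2,3,5-tri-O-(naphthalen-2-ylmethyl)-D-xylofuranose (lactol, anomer mixture)
Conditions: 1 M aq. HCl/1,4-dioxane (1:2), 70 °C
Reagents that add atoms: water, O
Why: Acid hydrolysis of the furanoside acetal through the ring oxocarbenium ion; the ethers and the vinyl group are inert, and ionisation at the allylic quaternary carbon is disfavoured by its two β-oxygens.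

Step 10
Reactants: 13 4-C-ethenyl-2,3,5-tri-O-(naphthalen-2-ylmethyl)-D-xylofuranose; 14 vinylmagnesium bromide
Product: 15 6-C-ethenyl-1,2-dideoxy-4,5,7-tri-O-(naphthalen-2-ylmethyl)-D-ido-hept-1-enitol (acyclic diene with free O1-H and O4-H)
Conditions: CH2=CHMgBr (5 equiv), THF, −20 °C → rt; aq. NH4Cl
Reagents that add atoms: vinylmagnesium bromide, C=C[Mg]Br
Why: The first equivalent deprotonates the lactol, which opens to the magnesium alkoxide of the hydroxy aldehyde; vinyl then adds to the aldehyde held in a five-membered chelate with the neighbouring NAP-oxy group (Cram chelate control), from the side away from the chain. This should give O4 threo to O3, which is the lower-face O4 of the ring, and the former ring oxygen appears as the tertiary hydroxyl O1.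

Step 11
Reactants: 15 6-C-ethenyl-1,2-dideoxy-4,5,7-tri-O-(naphthalen-2-ylmethyl)-D-ido-hept-1-enitol
Product: 16 3-O-(tert-butyldimethylsilyl) ether of 15 (ring numbering: O4-TBS, tertiary O1-H free)
Conditions: TBSCl, imidazole, DMAP (cat.), DMF, 40 °C
Reagents that add atoms: tert-butyldimethylsilyl chloride, CC(C)(C)[Si](C)(C)Cl
Why: Silylation of the secondary allylic hydroxyl; a tertiary alcohol does not react with the silyl chloride under these conditions.

Step 12
Reactants: 16 3-O-(tert-butyldimethylsilyl) ether of 15
Product: 17 cyclohex-5-en-1-ol with 1-CH2O-NAP (upper face), O1-H, 2-O-NAP and 4-O-TBS (lower face), 3-O-NAP (upper face)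
Conditions: second-generation Grubbs catalyst (H2IMes)(PCy3)Cl2Ru=CHPh (5 mol %), CH2Cl2 (0.005 M), 40 °C
Reagents that add atoms: none
Why: Ring-closing olefin metathesis: after loss of PCy3 the ruthenium benzylidene exchanges with the more accessible vinyl group on the secondary carbon C4, the new alkylidene adds across the vinyl group on C1 by [2+2] cycloaddition, and retro-[2+2] of the ruthenacyclobutane releases the cyclohexene and a ruthenium methylidene that carries the chain. The closest known reaction type is the metathesis closure of sugar-derived 1,7-dienes bearing a free tertiary allylic hydroxyl to carbasugar cyclohexenes. The one ring formed is the six-membered carbocycle, closed by intramolecular alkylidene–alkene metathesis between the two terminal vinyl groups. No stereocentre is created and none is touched, since the conditions are neutral and C1–C4 stay sp3. The selectivity needed is cyclisation over cross-metathesis; high dilution, the ease of six-ring closure and the four contiguous substituted carbons, which can all hold their substituents equatorially in the forming ring, secure it. The free tertiary hydroxyl keeps the quaternary allylic position small and is tolerated by the catalyst, while the secondary allylic oxygen is silylated so that ruthenium hydride species cannot isomerise a vinyl carbinol to a ketone. Irreversible loss of ethene drives the reaction.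

Step 13
Reactants: 17 cyclohex-5-en-1-ol (metathesis product)
Product: 18 1-O-triethylsilyl ether of 17
Conditions: TESOTf, 2,6-lutidine, CH2Cl2, −78 → 0 °C
Reagents that add atoms: triethylsilyl trifluoromethanesulfonate, CC[Si](CC)(CC)OS(=O)(=O)C(F)(F)F
Why: Silyl triflate silylation of the tertiary alcohol; it removes the hydrogen bond that would guide a peracid to the lower face and puts a bulky pseudo-axial silyloxy group on that face.

Step 14
Reactants: 18 1-O-triethylsilyl ether of 17
Product: 19 upper-face 5,6-oxirane of 18
Conditions: m-CPBA (3 equiv), CH2Cl2/aq. pH 7 phosphate buffer, 0 °C → rt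
Reagents that add atoms: 3-chloroperoxybenzoic acid, OOC(=O)c1cccc(Cl)c1
Why: Prilezhaev epoxidation; both allylic silyloxy groups (O1 pseudo-axial, O4) shield the lower face, so the peracid should add from the upper face and set C5 and C6.

Step 15
Reactants: 19 upper-face 5,6-oxirane of 18
Product: 21 lower-face 1,6-oxirane 4,5-diol tris-NAP ether, via desilylated 5,6-epoxy diol 20 (not isolated)
Conditions: n-Bu4NF (4 equiv), THF, 0 °C → rt; then 1 M aq. NaOH, t-BuOH, rt
Reagents that add atoms: none
Why: Fluoride removes both silyl groups; the O1 alkoxide, anti to the C6–O bond, opens the oxirane at C6 with inversion (Payne rearrangement), giving the lower-face C1–C6 oxirane and the upper-face O5. The competing migration towards C4 through O4 is reversible, and the equilibrium should favour the trisubstituted oxirane with two secondary hydroxyls; no ester is present to migrate.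

Step 16
Reactants: 21 lower-face 1,6-oxirane 4,5-diol tris-NAP ether
Product: 22 4,5-bis-O-triethylsilyl ether of 21
Conditions: TESOTf (2.5 equiv), 2,6-lutidine, CH2Cl2, −78 → 0 °C
Reagents that add atoms: triethylsilyl trifluoromethanesulfonate, CC[Si](CC)(CC)OS(=O)(=O)C(F)(F)F
Why: Silylation of both secondary hydroxyls with a non-nucleophilic base that leaves the oxirane alone; the silyl ethers mark O4 and O5 as the oxygens that stay free in the target.

Step 17
Reactants: 22 4,5-bis-O-triethylsilyl ether of 21
Product: 23 2,3-diol with free C7 hydroxyl (4,5-bis-O-TES 1,6-oxirane triol)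
Conditions: DDQ (6 equiv), CH2Cl2/aq. pH 7 phosphate buffer (10:1), rt
Reagents that add atoms: none
Why: Oxidative cleavage of the three NAP ethers by hydride abstraction and hydrolysis of the oxocarbenium ions; buffered two-phase conditions protect the oxirane and the silyl ethers.

Step 18
Reactants: 23 4,5-bis-O-TES 1,6-oxirane triol
Product: 24 C7 benzoate of 23
Conditions: BzCl (1.1 equiv), 2,4,6-collidine, CH2Cl2, −40 → −20 °C
Reagents that add atoms: benzoyl chloride, O=C(Cl)c1ccccc1
Why: Rate-selective acylation of the primary hydroxyl; O2-H is flanked by the quaternary C1 and O3-H by a silyloxy carbon, so both react much more slowly at low temperature.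

Step 19
Reactants: 24 C7 benzoate of 23
Product: 25 2,3-di-O-acetate of 24
Conditions: Ac2O, pyridine, DMAP (cat.), CH2Cl2, 0 °C → rt
Reagents that add atoms: acetic anhydride, CC(=O)OC(C)=O
Why: DMAP-catalysed acetylation of the two remaining secondary hydroxyls; no free hydroxyl is left next to an ester, so no acyl migration is possible.

Step 20
Reactants: 25 2,3-di-O-acetate of 24
Product: 26 [(1S,2R,3S,4R,5R,6S)-2,3-bis(acetyloxy)-4,5-dihydroxy-7-oxabicyclo[4.1.0]heptan-1-yl]methyl benzoate (CNP0171674.1)
Conditions: HF·pyridine, pyridine, THF, 0 °C → rt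
Reagents that add atoms: none
Why: Buffered fluoride cleavage of the two triethylsilyl ethers under weakly acidic conditions, in which acetyl migration is slow and the oxirane is not opened.

## Compound list

1 | 1,2:5,6-di-O-isopropylidene-α-D-glucofuranose | CC1(C)OC[C@@H](O1)[C@H]2O[C@@H]3OC(C)(C)O[C@@H]3[C@H]2O | starting material
2 | 1,2:5,6-di-O-isopropylidene-3-O-(4-methoxybenzyl)-α-D-glucofuranose | CC1(C)OC[C@@H](O1)[C@H]2O[C@@H]3OC(C)(C)O[C@@H]3[C@H]2OCc4ccc(OC)cc4 | intermediate
3 | 1,2-O-isopropylidene-3-O-(4-methoxybenzyl)-α-D-glucofuranose | OC[C@@H](O)[C@H]1O[C@@H]2OC(C)(C)O[C@@H]2[C@H]1OCc1ccc(OC)cc1 | intermediate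
4 | formaldehyde | C=O | starting material
5 | 1,2-O-isopropylidene-3-O-(4-methoxybenzyl)-α-D-xylo-pentodialdo-1,4-furanose (not isolated) | O=C[C@H]1O[C@@H]2OC(C)(C)O[C@@H]2[C@H]1OCc1ccc(OC)cc1 | intermediate
6 | 4-C-(hydroxymethyl) aldol adduct of 5, both C4 epimers (not isolated) | O=CC1(CO)O[C@@H]2OC(C)(C)O[C@@H]2[C@H]1OCc1ccc(OC)cc1 | intermediate
7 | 4-C-(hydroxymethyl)-1,2-O-isopropylidene-3-O-(4-methoxybenzyl)-β-L-threo-pentofuranose (xylo-derived furanose with two hydroxymethyl groups on C4) | OCC1(CO)O[C@@H]2OC(C)(C)O[C@@H]2[C@H]1OCc1ccc(OC)cc1 | intermediate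
8 | 4-C-(hydroxymethyl)-1,2-O-isopropylidene-3,5-O-(4-methoxybenzylidene)-α-D-xylofuranose (arm cis to O3 in the acetal, arm trans to O3 free) | OC[C@@]12COC(c3ccc(OC)cc3)O[C@@H]1[C@H]4OC(C)(C)O[C@H]4O2 | intermediate
9 | 4-C-formyl-1,2-O-isopropylidene-3,5-O-(4-methoxybenzylidene)-α-D-xylofuranose | O=C[C@@]12COC(c3ccc(OC)cc3)O[C@@H]1[C@H]4OC(C)(C)O[C@H]4O2 | intermediate
10 | 4-C-ethenyl-1,2-O-isopropylidene-3,5-O-(4-methoxybenzylidene)-α-D-xylofuranose | C=C[C@@]12COC(c3ccc(OC)cc3)O[C@@H]1[C@H]4OC(C)(C)O[C@H]4O2 | intermediate
11 | methyl 4-C-ethenyl-D-xylofuranoside (anomer mixture) | C=C[C@]1(CO)OC(OC)[C@H](O)[C@H]1O | intermediate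
12 | methyl 4-C-ethenyl-2,3,5-tri-O-(naphthalen-2-ylmethyl)-D-xylofuranoside (anomer mixture) | C=C[C@]1(COCc2ccc3ccccc3c2)OC(OC)[C@H](OCc2ccc3ccccc3c2)[C@H]1OCc2ccc3ccccc3c2 | intermediate
13 | 4-C-ethenyl-2,3,5-tri-O-(naphthalen-2-ylmethyl)-D-xylofuranose (lactol, anomer mixture) | C=C[C@]1(COCc2ccc3ccccc3c2)OC(O)[C@H](OCc2ccc3ccccc3c2)[C@H]1OCc2ccc3ccccc3c2 | intermediate
14 | vinylmagnesium bromide | C=C[Mg]Br | starting material
15 | 6-C-ethenyl-1,2-dideoxy-4,5,7-tri-O-(naphthalen-2-ylmethyl)-D-ido-hept-1-enitol (ring numbering: free O1-H and O4-H, NAP on O2, O3, O7) | C=C[C@@](O)(COCc1ccc2ccccc2c1)[C@H](OCc1ccc2ccccc2c1)[C@@H](OCc1ccc2ccccc2c1)[C@H](O)C=C | intermediate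
16 | 3-O-(tert-butyldimethylsilyl) ether of 15 (ring numbering: O4-TBS, O1-H free); metathesis precursor | C=C[C@@](O)(COCc1ccc2ccccc2c1)[C@H](OCc1ccc2ccccc2c1)[C@@H](OCc1ccc2ccccc2c1)[C@H](O[Si](C)(C)C(C)(C)C)C=C | intermediate
17 | cyclohex-5-en-1-ol: 1-CH2O-NAP upper; O1-H, 2-O-NAP, 4-O-TBS lower; 3-O-NAP upper; metathesis product | O[C@]1(COCc2ccc3ccccc3c2)[C@H](OCc2ccc3ccccc3c2)[C@@H](OCc2ccc3ccccc3c2)[C@H](O[Si](C)(C)C(C)(C)C)C=C1 | intermediate
18 | 1-O-triethylsilyl ether of 17 | CC[Si](CC)(CC)O[C@]1(COCc2ccc3ccccc3c2)[C@H](OCc2ccc3ccccc3c2)[C@@H](OCc2ccc3ccccc3c2)[C@H](O[Si](C)(C)C(C)(C)C)C=C1 | intermediate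
19 | upper-face 5,6-oxirane of 18 | CC[Si](CC)(CC)O[C@]1(COCc2ccc3ccccc3c2)[C@H](OCc2ccc3ccccc3c2)[C@@H](OCc2ccc3ccccc3c2)[C@H](O[Si](C)(C)C(C)(C)C)[C@H]2O[C@@H]12 | intermediate
20 | upper-face 5,6-oxirane with free O1-H and O4-H (not isolated) | O[C@]1(COCc2ccc3ccccc3c2)[C@H](OCc2ccc3ccccc3c2)[C@@H](OCc2ccc3ccccc3c2)[C@H](O)[C@H]2O[C@@H]12 | intermediate
21 | lower-face 1,6-oxirane with O4-H lower and O5-H upper; NAP on O2, O3, O7 | O1[C@]2(COCc3ccc4ccccc4c3)[C@H](OCc3ccc4ccccc4c3)[C@@H](OCc3ccc4ccccc4c3)[C@H](O)[C@@H](O)[C@H]12 | intermediate
22 | 4,5-bis-O-triethylsilyl ether of 21 | O1[C@]2(COCc3ccc4ccccc4c3)[C@H](OCc3ccc4ccccc4c3)[C@@H](OCc3ccc4ccccc4c3)[C@H](O[Si](CC)(CC)CC)[C@@H](O[Si](CC)(CC)CC)[C@H]12 | intermediate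
23 | 4,5-bis-O-TES 1,6-oxirane with free O2-H, O3-H and C7-OH | O1[C@]2(CO)[C@H](O)[C@@H](O)[C@H](O[Si](CC)(CC)CC)[C@@H](O[Si](CC)(CC)CC)[C@H]12 | intermediate
24 | C7 benzoate of 23 | O1[C@]2(COC(=O)c3ccccc3)[C@H](O)[C@@H](O)[C@H](O[Si](CC)(CC)CC)[C@@H](O[Si](CC)(CC)CC)[C@H]12 | intermediate
25 | 2,3-di-O-acetate of 24 | O1[C@]2(COC(=O)c3ccccc3)[C@H](OC(C)=O)[C@@H](OC(C)=O)[C@H](O[Si](CC)(CC)CC)[C@@H](O[Si](CC)(CC)CC)[C@H]12 | intermediate
26 | [(1S,2R,3S,4R,5R,6S)-2,3-bis(acetyloxy)-4,5-dihydroxy-7-oxabicyclo[4.1.0]heptan-1-yl]methyl benzoate | CC(=O)O[C@H]1[C@H](O)[C@@H](O)[C@@H]2O[C@]2(COC(=O)c2ccccc2)[C@@H]1OC(C)=O | target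

## Step count and least certain steps

Total step count: 20. Longest linear sequence: 20 steps (1 to 26); formaldehyde 4 and vinylmagnesium bromide 14 enter as reagents in steps 3 and 10.

**Step 12 (key step).** The vinyl group on the quaternary carbinol may be engaged too slowly. Intermolecular metathesis to oligomers, or double-bond migration by ruthenium hydride species formed from a decomposing catalyst, could then compete with closure. Fallback by carbonyl coupling instead of metathesis: from 16, both vinyl groups would be cleaved (OsO4 cat., NaIO4, 2,6-lutidine, dioxane/H2O) to the dialdehyde F1. SmI2 (THF, t-BuOH, −78 °C) would close the ring by pinacol coupling to the cis-5,6-diol F2, whose configuration at C5/C6 is immaterial. 1,1'-Thiocarbonyldiimidazole would give the cyclic thionocarbonate F3, and P(OMe)3 at reflux (Corey–Winter olefination) would return the cyclohexene 17.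

**Step 7.** Once O5 is free, prolonged exposure to acid can let the furanosides ring-expand to pyranosides, which would lead to the wrong ether pattern. Fallback in stages: from 10, pyridinium p-toluenesulfonate in MeOH at rt would remove only the benzylidene acetal and give the acetonide diol F4. NaH and 2-(bromomethyl)naphthalene would give the 3,5-di-O-NAP ether F5. Methanolic HCl would then open the 1,2-acetal to the methyl furanoside F6, which cannot ring-expand because O5 is capped. A second NAP alkylation at O2 rejoins the route at 12.

**Step 10.** Facial selectivity of the vinyl addition may be poor if non-chelated or β-chelated transition states compete, which would give the C4 epimer. Fallback setting C4 in the ring: from 13 the addition would be run without regard to selectivity, and the mixture of 15 and its C4 epimer F7 would be cyclised as free diols with the same ruthenium catalyst. This gives the cyclohexene-1,4-diol F10 and its 4-epimer F8. MnO2 would oxidise the secondary allylic alcohol of both to the single enone F9. NaBH4/CeCl3·7H2O (Luche reduction) should deliver hydride axially and give F10, with O4 trans to O3 on the lower face. TBSCl/imidazole on the secondary hydroxyl rejoins the route at 17.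

**Step 14.** The alkene is electron-poor and flanked by a quaternary carbon, so epoxidation may be slow and its facial selectivity incomplete. Fallback by dihydroxylation: from 18, OsO4 (cat.) with N-methylmorpholine N-oxide should add anti to both allylic silyloxy groups and give the upper-face cis-5,6-diol F11. Trimethyl orthoacetate with pyridinium p-toluenesulfonate, then acetyl bromide, would convert it through the acetoxonium ion into the trans-bromo acetate F12 (bromide at C5 on the lower face; the regioisomer converges). K2CO3 in MeOH removes the acetate, and the upper-face alkoxide displaces bromide to give the oxirane 19.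

**Step 17.** A hydroxyl freed early can capture the oxocarbenium ion of a neighbouring NAP ether (for instance between O2 and O7), and the resulting acetal can be over-oxidised to a naphthoate. The acidic hydroquinone may also strip a triethylsilyl group. Fallback by reduction instead of oxidation: from 22, hydrogenolysis (H2, Pd/C, EtOAc, rt) cleaves NAP ethers readily and should leave the isolated oxirane and the silyl ethers intact, giving 23 directly; no new compound is formed.

## Further compounds

F1 | step 12 | dialdehyde from cleavage of both vinyl groups of 16 (C5 and C6 as CHO) | O=C[C@@](O)(COCc1ccc2ccccc2c1)[C@H](OCc1ccc2ccccc2c1)[C@@H](OCc1ccc2ccccc2c1)[C@H](O[Si](C)(C)C(C)(C)C)C=O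
F2 | step 12 | pinacol product, cyclohexane-1,5,6-triol with cis-5,6-diol (C5/C6 configuration not fixed) | O[C@]1(COCc2ccc3ccccc3c2)[C@H](OCc2ccc3ccccc3c2)[C@@H](OCc2ccc3ccccc3c2)[C@H](O[Si](C)(C)C(C)(C)C)C(O)C1O
F3 | step 12 | cyclic 5,6-thionocarbonate of F2 | O[C@]1(COCc2ccc3ccccc3c2)[C@H](OCc2ccc3ccccc3c2)[C@@H](OCc2ccc3ccccc3c2)[C@H](O[Si](C)(C)C(C)(C)C)C2OC(=S)OC12
F4 | step 7 | 4-C-ethenyl-1,2-O-isopropylidene-α-D-xylofuranose | C=C[C@]1(CO)O[C@@H]2OC(C)(C)O[C@@H]2[C@H]1O
F5 | step 7 | 4-C-ethenyl-1,2-O-isopropylidene-3,5-di-O-(naphthalen-2-ylmethyl)-α-D-xylofuranose | C=C[C@]1(COCc4ccc5ccccc5c4)O[C@@H]2OC(C)(C)O[C@@H]2[C@H]1OCc4ccc5ccccc5c4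
F6 | step 7 | methyl 4-C-ethenyl-3,5-di-O-(naphthalen-2-ylmethyl)-D-xylofuranoside (anomer mixture) | C=C[C@]1(COCc4ccc5ccccc5c4)OC(OC)[C@H](O)[C@H]1OCc4ccc5ccccc5c4
F7 | step 10 | C4 epimer of 15 (O4 erythro to O3) | C=C[C@@](O)(COCc1ccc2ccccc2c1)[C@H](OCc1ccc2ccccc2c1)[C@@H](OCc1ccc2ccccc2c1)[C@@H](O)C=C
F8 | step 10 | 4-epi-cyclohex-5-ene-1,4-diol (O4-H upper face) | O[C@]1(COCc2ccc3ccccc3c2)[C@H](OCc2ccc3ccccc3c2)[C@@H](OCc2ccc3ccccc3c2)[C@@H](O)C=C1
F9 | step 10 | cyclohex-5-en-4-one with O1-H lower, 2-O-NAP lower, 3-O-NAP upper | O[C@]1(COCc2ccc3ccccc3c2)[C@H](OCc2ccc3ccccc3c2)[C@@H](OCc2ccc3ccccc3c2)C(=O)C=C1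
F10 | step 10 | cyclohex-5-ene-1,4-diol (O1-H and O4-H lower face) | O[C@]1(COCc2ccc3ccccc3c2)[C@H](OCc2ccc3ccccc3c2)[C@@H](OCc2ccc3ccccc3c2)[C@H](O)C=C1
F11 | step 14 | upper-face cis-5,6-diol of 18 | CC[Si](CC)(CC)O[C@]1(COCc2ccc3ccccc3c2)[C@H](OCc2ccc3ccccc3c2)[C@@H](OCc2ccc3ccccc3c2)[C@H](O[Si](C)(C)C(C)(C)C)[C@@H](O)[C@H]1O
F12 | step 14 | trans-bromo acetate: 5-bromo lower face, 6-acetoxy upper face | CC[Si](CC)(CC)O[C@]1(COCc2ccc3ccccc3c2)[C@H](OCc2ccc3ccccc3c2)[C@@H](OCc2ccc3ccccc3c2)[C@H](O[Si](C)(C)C(C)(C)C)[C@H](Br)[C@H]1OC(C)=O
F0 | step 17 | none | none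
A1 | alternative 1 | 4-(benzoyloxymethyl)-4-hydroxycyclohexa-2,5-dienone (para-quinol) | O=C1C=CC(O)(COC(=O)c2ccccc2)C=C1
A2 | alternative 1 | cis-fused phenylboronate of the 1,2-diol enone | O=C1C=C[C@]2(COC(=O)c3ccccc3)OB(c3ccccc3)O[C@@H]2C1
A3 | alternative 2 | 1-(benzoyloxymethyl)cyclohexa-1,3-diene with free 2-hydroxyl and trans 3-acetate | O[C@@H]1[C@@H](OC(C)=O)C=CC=C1COC(=O)c1ccccc1
A4 | alternative 2 | bicyclic endoperoxide (2,3-dioxabicyclo[2.2.2]octene) | O[C@@H]1[C@@H](OC(C)=O)[C@H]2C=C[C@]1(COC(=O)c3ccccc3)OO2
A5 | alternative 3 | (1S,2R)-1,2-dihydroxycyclohexa-3,5-diene-1-carboxylic acid (benzoic acid ipso,ortho-cis-dihydrodiol) | O[C@]1(C(=O)O)[C@H](O)C=CC=C1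
A6 | alternative 3 | lower-face 4,5-oxirane with O1-H lower, O6-H upper, 2,3-bis-PMB ether, C7 benzoate | O[C@]1(COC(=O)c2ccccc2)[C@H](OCc2ccc(OC)cc2)[C@@H](OCc2ccc(OC)cc2)[C@@H]2O[C@@H]2[C@H]1O
A7 | alternative 3 | target skeleton as 2,3-bis-PMB ether 4,5-diol | COc3ccc(cc3)CO[C@H]1[C@H](O)[C@@H](O)[C@@H]2O[C@]2(COC(=O)c3ccccc3)[C@@H]1OCc3ccc(OC)cc3
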